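**Retrosynthetic overview**

1. Target 25 is 7,9-di-O-isovaleryl-longipin-2-en-1-one; allylic oxidation at C1 (pinene → verbenone type), esterification and removal of a bridgehead C4 hydroxyl lead back to tricyclic diol 17.
2. Feature the strategy rests on: the cyclobutane C4–C5–C11–C10, whose methyl-bearing quaternary C10 is bonded to oxygenated C9 (a tertiary β-oxy radical, i.e. a C9–C10 epoxide) and lies 1,3 to C4 across the six-membered ring C1–C2–C3–C4–C5–C11, a ring that with C10 and both methyl groups is (R)-carvone.
3. Key disconnection C4–C10: Cp2TiCl opens the C9–C10 epoxide of cis-fused cyclohexenone–cycloheptane 15 and the C10 radical adds 4-exo to the C4 ketone.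
4. 15 comes from epoxidation and ring-closing metathesis (C9=C10) of cis diene 13; 13 from carvone by α′-Michael addition to nitroalkene 2 (C5–C6), Nef reaction, asymmetric allylation (C7–C8), silylation and kinetic protonation at C5.
5. Ring order: six-membered ring from carvone, then seven-membered ring C5–C6–C7–C8–C9–C10–C11 by metathesis, then the four-membered ring by the titanocene closure.

Key step: step 8

Remark: the (R)-configured phosphoric acid of step 3 is assumed to deliver allyl to the Re face of aldehyde 7, as it does with simple aldehydes; if the hindered aldehyde responds in the opposite sense, the (S)-acid is used. Tricyclic compounds carry the longipinane numbers C1–C11 of the overview, and these numbers are also used for the corresponding atoms of the earlier intermediates.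

**Route**

Step 1
Reactants: 1 (R)-carvone; 2 2-methyl-1-nitroprop-1-ene
Product: 5 (5R,6R)-2-methyl-6-(2-methyl-1-nitropropan-2-yl)-5-(prop-1-en-2-yl)cyclohex-2-en-1-one (side chain trans to isopropenyl), via lithium dienolate 3 (not isolated), via lithium nitronate 4 (not isolated)
Conditions: LiN(iPr)2 (LDA), THF, −78 °C; then 2, −78 °C; AcOH, −78 °C
Reagents that add atoms: none
Why: Kinetic deprotonation gives the cross-conjugated α′-dienolate, which should undergo Michael addition to the nitroalkene at its fully substituted β-carbon anti to the isopropenyl group (C5–C6 bond, trans; this centre is reset in step 5), and the cold acetic acid quench protonates the nitronate before it can add to C2.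

Step 2
Reactants: 5
Product: 7 2-methyl-2-[(1R,6R)-3-methyl-2-oxo-6-(prop-1-en-2-yl)cyclohex-3-en-1-yl]propanal, via sodium nitronate 6 (not isolated)
Conditions: NaOMe, MeOH, 0 °C; then aq. TiCl3, NH4OAc (pH 5–6), 0 °C → rt
Reagents that add atoms: water, O
Why: Nef reaction in its reductive form, in which titanium trichloride reduces the nitronate through the oxime to the imine that hydrolyses to the aldehyde near neutral pH, conditions the enone and the isopropenyl group should survive, while the quaternary C6 keeps the aldehyde from enolising or closing to a furan.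

Step 3
Reactants: 7; 8 allylboronic acid pinacol ester
Product: 10 (5R,6R)-6-[(3R)-3-hydroxy-2-methylhex-5-en-2-yl]-2-methyl-5-(prop-1-en-2-yl)cyclohex-2-en-1-one, via pinacol borate 9 (not isolated)
Conditions: (R)-TRIP (3,3′-bis(2,4,6-triisopropylphenyl)-BINOL hydrogen phosphate, 5 mol%), toluene, −30 °C; aq. work-up
Reagents that add atoms: none
Why: Chiral phosphoric acid-catalysed allylboration through a closed chair transition state in which the acid binds the boronate oxygen and the formyl hydrogen, so that allyl should be delivered to the Re face and C7 set as R under reagent control, the aldehyde reacting in preference to the hindered conjugated ketone.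

Step 4
Reactants: 10
Product: 11 (5R,6R)-6-[(3R)-3-(tert-butyldimethylsilyloxy)-2-methylhex-5-en-2-yl]-2-methyl-5-(prop-1-en-2-yl)cyclohex-2-en-1-one
Conditions: TBSOTf, 2,6-lutidine, CH2Cl2, −78 → 0 °C
Reagents that add atoms: tert-butyldimethylsilyl triflate, CC(C)(C)[Si](C)(C)OS(=O)(=O)C(F)(F)F
Why: Silylation of the hindered secondary alcohol with a silyl triflate and a non-nucleophilic base removes the acidic proton before step 5, prevents hemiketal formation with the C4 ketone and later shields one face of the C9=C10 alkene.

Step 5
Reactants: 11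
Product: 13 (5R,6S)-6-[(3R)-3-(tert-butyldimethylsilyloxy)-2-methylhex-5-en-2-yl]-2-methyl-5-(prop-1-en-2-yl)cyclohex-2-en-1-one (side chain cis to isopropenyl), via lithium enolate 12 (not isolated)
Conditions: LiN(iPr)2 (LDA), THF, −78 → −30 °C; then AcOH/THF, −78 °C; cold pH 7 work-up
Reagents that add atoms: none
Why: Deprotonation at the only α-hydrogen followed by kinetic protonation of the enolate, in which A(1,2) strain with the quaternary side chain turns the isopropenyl group pseudoaxial so that the proton should enter C5 anti to it and leave the side chain cis to the isopropenyl group (the contra-thermodynamic epimer).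

Step 6
Reactants: 13
Product: 14 (4aR,8R,9aS)-8-(tert-butyldimethylsilyloxy)-2,5,9,9-tetramethyl-4,4a,7,8,9,9a-hexahydro-1H-benzo[7]annulen-1-one (cis-fused; silyloxy group on the face opposite to the two ring-fusion hydrogens)
Conditions: second-generation Grubbs catalyst (H2IMes)(PCy3)Cl2Ru=CHPh (5 mol%), CH2Cl2 (0.005 M), 40 °C
Reagents that add atoms: none
Why: Ring-closing olefin metathesis in which the catalyst loads on the terminal alkene and closes onto the isopropenyl group to give the trisubstituted cycloheptene with loss of ethylene, the cis arms giving the cis-fused bicycle and the electron-poor enone alkene staying out.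

Step 7
Reactants: 14
Product: 15 5,6-epoxide of 14 (C9–C10 epoxide in longipinane numbers; epoxide oxygen on the face of the seven-membered ring that carries both ring-fusion hydrogens, anti to the silyloxy group)
Conditions: mCPBA, NaHCO3, CH2Cl2, 0 °C
Reagents that add atoms: 3-chloroperbenzoic acid, OOC(=O)c1cccc(Cl)c1
Why: Prilezhaev epoxidation of the electron-rich trisubstituted C9=C10 alkene (the enone alkene is inert) from the convex face of the cis-fused bicycle, syn to H11 and H5 and anti to C1 and the C7 silyloxy group, which should set C9 and C10.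

Step 8
Reactants: 15
Product: 17 7-(tert-butyldimethylsilyloxy)longipin-2-ene-4,9-diol (bridgehead 4-OH; 9-OH directed toward the C11 bridgehead, 7-O toward the C4 bridgehead), via titanium dialkoxide 16 (not isolated)
Conditions: Cp2TiCl (from Cp2TiCl2 and Mn dust, THF), added slowly to 15 in THF (0.01 M), rt; then aq. NaH2PO4
Reagents that add atoms: none
Why: Single-electron transfer from Cp2TiCl (trivalent titanium) breaks the epoxide C–O bond at the more substituted carbon C10, so that a tertiary radical results there while C9 carries a titanium alkoxide and keeps its epoxide configuration. Because C10 stands axial on C11 in the cis-fused bicycle, the radical centre sits above C4 and attacks the carbonyl carbon of the Cp2TiCl-coordinated ketone in a 4-exo-trig closure that forms C4–C10 and the cyclobutane C4–C5–C11–C10, the O–Ti bond formed making the addition irreversible. The closest known reaction is the Cp2TiCl-mediated cyclisation of 8,9-epoxycarvones to bridgehead pinene-type cyclobutanols. C4 is a bridgehead whose configuration follows from the 1,3-bridging itself, and C10 is set by the seven-membered ring, which keeps C9 on the side away from the C2=C3 bridge so that the methyl group ends syn to it. The step needs attack at the carbonyl carbon to outrun β-hydrogen loss, reduction of the radical and attack at the enone β-carbon C2; titanium coordination of the ketone, the cis fusion that places C10 over C4 and a low Cp2TiCl concentration should secure this.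

Step 9
Reactants: 17
Product: 18 7-(tert-butyldimethylsilyloxy)-9-(triethylsilyloxy)longipin-2-en-4-ol
Conditions: TESCl, imidazole, DMAP (cat.), CH2Cl2, 0 °C
Reagents that add atoms: chlorotriethylsilane, CC[Si](Cl)(CC)CC
Why: Silylation with a silyl chloride and imidazole should take the secondary C9 hydroxyl and leave the tertiary bridgehead C4 hydroxyl free.

Step 10
Reactants: 18
Product: 20 O-[7-(tert-butyldimethylsilyloxy)-9-(triethylsilyloxy)longipin-2-en-4-yl] S-methyl dithiocarbonate, via sodium xanthate 19 (not isolated)
Conditions: NaH, CS2, imidazole (cat.), THF, 0 °C → rt; then MeI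
Reagents that add atoms: carbon disulfide, S=C=S; iodomethane, CI
Why: Xanthate formation (first half of a Barton–McCombie deoxygenation) by addition of the bridgehead alkoxide to carbon disulfide and S-methylation; a tertiary xanthate is usable here because Chugaev elimination or allylic rearrangement would need a bridgehead alkene.

Step 11
Reactants: 20
Product: 21 7-(tert-butyldimethylsilyloxy)-9-(triethylsilyloxy)longipin-2-ene (C4–H)
Conditions: Bu3SnH, AIBN, toluene, 110 °C
Reagents that add atoms: none
Why: Barton–McCombie deoxygenation in which the stannyl radical adds to the thiocarbonyl group, β-scission releases the C4 bridgehead radical and hydrogen transfer from the stannane gives C4–H with the configuration imposed by the cage, the σ-radical being trapped faster than the cyclobutane can open.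

Step 12
Reactants: 21
Product: 22 longipin-2-ene-7,9-diol
Conditions: Bu4NF (TBAF), THF, 50 °C
Reagents that add atoms: none
Why: Fluoride-mediated desilylation should remove both silyl ethers under basic conditions, which the acid-sensitive pinene-type alkene tolerates.

Step 13
Reactants: 22 longipin-2-ene-7,9-diol; 23 isovaleryl chloride (3-methylbutanoyl chloride)
Product: 24 longipin-2-ene-7,9-diyl bis(3-methylbutanoate)
Conditions: 23 (3 equiv in all), DMAP, pyridine, CH2Cl2, rt → 40 °C
Reagents that add atoms: isovaleryl chloride (second equivalent of 23), CC(C)CC(Cl)=O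
Why: DMAP-catalysed acylation (acyl transfer through the N-acylpyridinium ion) in which each of the two hindered secondary alcohols takes up one molecule of the acid chloride, so that two equivalents are consumed and an excess can be used because no other hydroxyl remains.

Step 14
Reactants: 24
Product: 25 7,9-bis(3-methylbutanoyloxy)longipin-2-en-1-one (2,6,6,9-tetramethyl-11-oxotricyclo[5.4.0.0^2,8]undec-9-ene-3,5-diyl bis(3-methylbutanoate)), the target
Conditions: CrO3, 3,5-dimethylpyrazole, CH2Cl2, −20 °C
Reagents that add atoms: chromium trioxide, O=[Cr](=O)=O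
Why: Allylic oxidation with hexavalent chromium (CrO3·3,5-dimethylpyrazole), the α-pinene → verbenone conversion: C1 is the only allylic methylene, oxygenation at either end of the C1–C2–C3 allyl system converges on the C1 ketone with the alkene at C2=C3, and the bridgehead C4–H cannot be drawn into conjugation.

**Compound list**

1 | (R)-carvone | CC1=CC[C@H](CC1=O)C(C)=C | starting material
2 | 2-methyl-1-nitroprop-1-ene | CC(C)=C[N+](=O)[O-] | starting material
3 | lithium (R)-6-methyl-3-(prop-1-en-2-yl)cyclohexa-1,5-dien-1-olate (α′-dienolate of 1) | CC1=CC[C@@H](C(C)=C)C=C1[O-].[Li+] | intermediate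
4 | lithium nitronate of 5 | CC1=CC[C@@H](C(C)=C)[C@@H](C1=O)C(C)(C)C=[N+]([O-])[O-].[Li+] | intermediate
5 | (5R,6R)-2-methyl-6-(2-methyl-1-nitropropan-2-yl)-5-(prop-1-en-2-yl)cyclohex-2-en-1-one | CC1=CC[C@@H](C(C)=C)[C@@H](C1=O)C(C)(C)C[N+](=O)[O-] | intermediate
6 | sodium nitronate of 5 | CC1=CC[C@@H](C(C)=C)[C@@H](C1=O)C(C)(C)C=[N+]([O-])[O-].[Na+] | intermediate
7 | 2-methyl-2-[(1R,6R)-3-methyl-2-oxo-6-(prop-1-en-2-yl)cyclohex-3-en-1-yl]propanal | CC1=CC[C@@H](C(C)=C)[C@@H](C1=O)C(C)(C)C=O | intermediate
8 | allylboronic acid pinacol ester | C=CCB1OC(C)(C)C(C)(C)O1 | starting material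
9 | pinacol borate (O–Bpin) of 10 | CC1=CC[C@@H](C(C)=C)[C@@H](C1=O)C(C)(C)[C@H](OB2OC(C)(C)C(C)(C)O2)CC=C | intermediate
10 | (5R,6R)-6-[(3R)-3-hydroxy-2-methylhex-5-en-2-yl]-2-methyl-5-(prop-1-en-2-yl)cyclohex-2-en-1-one | CC1=CC[C@@H](C(C)=C)[C@@H](C1=O)C(C)(C)[C@H](O)CC=C | intermediate
11 | (5R,6R)-6-[(3R)-3-(tert-butyldimethylsilyloxy)-2-methylhex-5-en-2-yl]-2-methyl-5-(prop-1-en-2-yl)cyclohex-2-en-1-one | CC1=CC[C@@H](C(C)=C)[C@@H](C1=O)C(C)(C)[C@H](O[Si](C)(C)C(C)(C)C)CC=C | intermediate
12 | lithium C4–C5 enolate of 11 | CC1=CC[C@@H](C(C)=C)C(=C1[O-])C(C)(C)[C@H](O[Si](C)(C)C(C)(C)C)CC=C.[Li+] | intermediate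
13 | (5R,6S)-6-[(3R)-3-(tert-butyldimethylsilyloxy)-2-methylhex-5-en-2-yl]-2-methyl-5-(prop-1-en-2-yl)cyclohex-2-en-1-one | CC1=CC[C@@H](C(C)=C)[C@H](C1=O)C(C)(C)[C@H](O[Si](C)(C)C(C)(C)C)CC=C | intermediate
14 | (4aR,8R,9aS)-8-(tert-butyldimethylsilyloxy)-2,5,9,9-tetramethyl-4,4a,7,8,9,9a-hexahydro-1H-benzo[7]annulen-1-one (cis-fused) | CC1=CC[C@@H]2[C@H](C1=O)C(C)(C)[C@H](O[Si](C)(C)C(C)(C)C)CC=C2C | intermediate
15 | 5,6-epoxide of 14 (C9–C10 epoxide, oxygen syn to the ring-fusion hydrogens) | CC1=CC[C@@H]2[C@H](C1=O)C(C)(C)[C@H](O[Si](C)(C)C(C)(C)C)C[C@H]3O[C@@]23C | intermediate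
16 | bis(chlorotitanocene) 4,9-dialkoxide of 17 | CC1=CC[C@@H]2[C@@H]3[C@@]1(O[Ti](Cl)(C4C=CC=C4)C4C=CC=C4)[C@@]2(C)[C@H](O[Ti](Cl)(C4C=CC=C4)C4C=CC=C4)C[C@@H](O[Si](C)(C)C(C)(C)C)C3(C)C | intermediate
17 | 7-(tert-butyldimethylsilyloxy)longipin-2-ene-4,9-diol | CC1=CC[C@@H]2[C@@H]3[C@@]1(O)[C@@]2(C)[C@H](O)C[C@@H](O[Si](C)(C)C(C)(C)C)C3(C)C | intermediate
18 | 7-(tert-butyldimethylsilyloxy)-9-(triethylsilyloxy)longipin-2-en-4-ol | CC1=CC[C@@H]2[C@@H]3[C@@]1(O)[C@@]2(C)[C@H](O[Si](CC)(CC)CC)C[C@@H](O[Si](C)(C)C(C)(C)C)C3(C)C | intermediate
19 | sodium O-alkyl dithiocarbonate of 18 | CC1=CC[C@@H]2[C@@H]3[C@@]1(OC(=S)[S-])[C@@]2(C)[C@H](O[Si](CC)(CC)CC)C[C@@H](O[Si](C)(C)C(C)(C)C)C3(C)C.[Na+] | intermediate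
20 | O-[7-(tert-butyldimethylsilyloxy)-9-(triethylsilyloxy)longipin-2-en-4-yl] S-methyl dithiocarbonate | CC1=CC[C@@H]2[C@@H]3[C@@]1(OC(=S)SC)[C@@]2(C)[C@H](O[Si](CC)(CC)CC)C[C@@H](O[Si](C)(C)C(C)(C)C)C3(C)C | intermediate
21 | 7-(tert-butyldimethylsilyloxy)-9-(triethylsilyloxy)longipin-2-ene | CC1=CC[C@@H]2[C@@H]3[C@H]1[C@@]2(C)[C@H](O[Si](CC)(CC)CC)C[C@@H](O[Si](C)(C)C(C)(C)C)C3(C)C | intermediate
22 | longipin-2-ene-7,9-diol | CC1=CC[C@@H]2[C@@H]3[C@H]1[C@@]2(C)[C@H](O)C[C@@H](O)C3(C)C | intermediate
23 | isovaleryl chloride | CC(C)CC(Cl)=O | starting material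
24 | longipin-2-ene-7,9-diyl bis(3-methylbutanoate) | CC1=CC[C@@H]2[C@@H]3[C@H]1[C@@]2(C)[C@H](OC(=O)CC(C)C)C[C@@H](OC(=O)CC(C)C)C3(C)C | intermediate
25 | 7,9-bis(3-methylbutanoyloxy)longipin-2-en-1-one | CC1=CC(=O)[C@@H]2[C@@H]3[C@H]1[C@@]2(C)[C@H](OC(=O)CC(C)C)C[C@@H](OC(=O)CC(C)C)C3(C)C | target

**Step count**

Total steps: 14. Longest linear sequence: 14 steps (1 → 25).

**Steps most likely to fail**

Step 8. The tertiary C10 radical may lose a β-hydrogen to a second Cp2TiCl (isomerisation of the epoxide to an allylic alcohol) or be reduced before it closes the strained four-membered ring, and Lewis-acidic salts may rearrange the epoxide. The fallback sets out from 15 and comes back at 18: the same radical would be made from a halide and captured by samarium instead of titanium. MgBr2·OEt2 (Et2O, −20 °C) should open the epoxide at its tertiary carbon to the bromohydrin F1 (C10–Br, C9–OH with the epoxide configuration at C9). TESCl/imidazole should give the bromo silyl ether F2. SmI2 in THF/HMPA at −78 °C should cleave the C–Br bond and join C10 to the samarium-bound C4 carbonyl (samarium Barbier cyclisation), giving 18 after work-up, where the route resumes at step 10. Any organosamarium that expels the silyloxy group would only return dienone 14.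

Step 11. β-Scission of the stannyl adduct radical to a strained, non-stabilised bridgehead cyclobutyl radical may be too slow, so that the thiocarbonyl group is reduced without C–O cleavage. The fallback sets out from 18 and comes back at 21: it replaces the radical chain by electron-transfer cleavage, which favours the bridgehead position because a carbanion of high s-character is formed. The lithium alkoxide of 18 (n-BuLi, THF/TMEDA) would be phosphorylated with ClP(O)(NMe2)2 to the phosphorodiamidate F3, and lithium in ethylamine/THF with tert-butanol at 0 °C should cleave the C4–O bond to give 21. Both silyl ethers should survive, and a limited excess of metal should spare the trisubstituted alkene.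

Step 1. Proton transfer from the γ-methyl groups of the nitroalkene to the basic lithium enolate (deconjugation to the allylic nitronate, returning carvone) may outrun C–C bond formation at the hindered β-carbon, and the nitronate formed may add onward to C2. The fallback sets out from 1 and comes back at 5: it uses a non-basic nucleophile. LiN(iPr)2 then Me3SiCl should give the kinetic trimethylsilyl dienol ether F4. A Lewis acid-promoted Mukaiyama–Michael addition of F4 to 2 (TiCl2(OiPr)2 or SnCl4, CH2Cl2, −78 °C; aqueous work-up) should form the C5–C6 bond and release nitro ketone 5 on hydrolysis of the silyl group.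

**Further compounds**

F1 | step 8 | bromohydrin from 15: 5-bromo-6-hydroxy-5,6-dihydro derivative of 14 (C10–Br anti to C9–OH) | CC1=CC[C@@H]2[C@H](C1=O)C(C)(C)[C@H](O[Si](C)(C)C(C)(C)C)C[C@@H](O)[C@]2(C)Br
F2 | step 8 | triethylsilyl ether of F1 | CC1=CC[C@@H]2[C@H](C1=O)C(C)(C)[C@H](O[Si](C)(C)C(C)(C)C)C[C@@H](O[Si](CC)(CC)CC)[C@]2(C)Br
F3 | step 11 | 7-(tert-butyldimethylsilyloxy)-9-(triethylsilyloxy)longipin-2-en-4-yl N,N,N′,N′-tetramethylphosphorodiamidate | CC1=CC[C@@H]2[C@@H]3[C@@]1(OP(=O)(N(C)C)N(C)C)[C@@]2(C)[C@H](O[Si](CC)(CC)CC)C[C@@H](O[Si](C)(C)C(C)(C)C)C3(C)C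
F4 | step 1 | (R)-trimethyl{[6-methyl-3-(prop-1-en-2-yl)cyclohexa-1,5-dien-1-yl]oxy}silane | CC1=CC[C@@H](C(C)=C)C=C1O[Si](C)(C)C
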